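**Retrosynthetic overview**

1. Locants follow the target name: C1 bridgehead C–OMe, C2 C=O, C3 CH–OMe, C4 CH2, C5 allyl-bearing bridgehead, C6 CH–CH3, C7 CH–aryl, C8 CH–OH. C8–OH, C3–H and the phenol are adjusted last from bicyclo[3.2.1]oct-3-ene-2,8-dione 15.
2. 15 comes from a cationic (5+2) union of (E)-propenylarene 10 (C6, C7) with a 4-methoxyphenoxonium ion whose ring is C1–C2–C3–C4–C5–C8; bonds C5–C6 and C1–C7 form across the two ortho carbons, C8 being the phenol carbon.
3. That six-membered ring is not taken from aromatic stock. It is grown in the same flask from a four-membered ring: C8, C1, C2, C3 are the four ring carbons of dimethyl squarate 1, and C4, C5 are the alkene carbons of a (Z)-penta-1,4-dienyl group (ring opening to a dienylketene, 6π closure, then oxidation and cycloaddition).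
4. Enabling feature: the unbroken row of oxygen-bearing carbons C8(O)–C1(OMe)–C2(O)–C3(OMe) of the six-membered ring is the substitution pattern of a squaric ester, and C1 and C5 both flank C8, so they are the ortho positions of the phenol that the ring expansion delivers.
5. Ring order: cyclobutenone (from 1), then the six-membered ring by ring expansion, then the five-membered ring C1–C7–C6–C5–C8 by the cycloaddition; the enantiomers are separated directly afterwards.

Key step: step 5

Remark on the chemistry: the cycloaddition of step 5 is not enantioselective, so the single enantiomer is secured by the separation in step 6; 5 and 6 are racemic at a centre that disappears in step 5.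

**Step 1**
Reactants: 1 dimethyl squarate (3,4-dimethoxycyclobut-3-ene-1,2-dione); 2 pent-1-en-4-yne
Product: 5 2,3,4-trimethoxy-4-(pent-4-en-1-yn-1-yl)cyclobut-2-en-1-one, via lithium acetylide 3 (not isolated), via lithium alkoxide 4 (not isolated)
Conditions: 2, n-BuLi, THF, −78 °C; added to 1, THF, −78 °C; then MeOSO2CF3, −78 to 0 °C
Reagents that add atoms: methyl trifluoromethanesulfonate COS(=O)(=O)C(F)(F)F
Why: 1,2-addition of an alkynyllithium to one carbonyl of the squaric ester followed by O-methylation of the tertiary lithium alkoxide in the same flask, the new stereocentre being racemic and destroyed in step 5.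

**Step 2**
Reactants: 5 2,3,4-trimethoxy-4-(pent-4-en-1-yn-1-yl)cyclobut-2-en-1-one
Product: 6 2,3,4-trimethoxy-4-[(1Z)-penta-1,4-dien-1-yl]cyclobut-2-en-1-one
Conditions: H2 (1 atm, stopped at 1 equiv), Pd/CaCO3 poisoned with Pb(OAc)2, quinoline, EtOAc, 0 °C to rt
Reagents that add atoms: none
Why: Lindlar semihydrogenation delivers H2 syn on the poisoned palladium surface to give the (Z)-alkene and should stop there, the terminal alkene and the tetrasubstituted ring alkene being left under quinoline poisoning.

**Step 3**
Reactants: 7 5-bromo-2-methoxyphenol; 8 4,4,5,5-tetramethyl-2-[(1E)-prop-1-en-1-yl]-1,3,2-dioxaborolane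
Product: 9 2-methoxy-5-[(1E)-prop-1-en-1-yl]phenol
Conditions: Pd(PPh3)4 (3 mol %), K2CO3, 1,4-dioxane/H2O, 85 °C
Reagents that add atoms: none
Why: Suzuki–Miyaura coupling proceeds with retention of the (E) geometry of the alkenylboronate, and the free phenol is tolerated as its phenoxide.

**Step 4**
Reactants: 9 2-methoxy-5-[(1E)-prop-1-en-1-yl]phenol
Product: 10 {2-methoxy-5-[(1E)-prop-1-en-1-yl]phenoxy}tri(propan-2-yl)silane
Conditions: i-Pr3SiCl, imidazole, DMF, rt
Reagents that add atoms: chlorotri(propan-2-yl)silane CC(C)[Si](Cl)(C(C)C)C(C)C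
Why: imidazole-promoted silylation of the phenol gives an aryl silyl ether that should withstand PhI(OAc)2, hydride and catalytic base and keeps this phenol from being oxidised in step 5.

**Step 5**
Reactants: 6 2,3,4-trimethoxy-4-[(1Z)-penta-1,4-dien-1-yl]cyclobut-2-en-1-one; 10 {2-methoxy-5-[(1E)-prop-1-en-1-yl]phenoxy}tri(propan-2-yl)silane
Product: 14 rac-(1S*,5R*,6R*,7S*)-1,3-dimethoxy-7-{4-methoxy-3-[tri(propan-2-yl)silyloxy]phenyl}-6-methyl-5-(prop-2-en-1-yl)bicyclo[3.2.1]oct-3-ene-2,8-dione, via dienylketene 11 (not isolated), via phenol 12 (not isolated), via phenoxonium ion 13 (not isolated)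
Conditions: PhMe, 110 °C; cooled to −20 °C; 10 (2 equiv), (CF3)2CHOH, PhI(OAc)2 (1.1 equiv), −20 °C
Reagents that add atoms: none
Why: Moore rearrangement and oxidative phenol–alkene (5+2) cycloaddition run in one flask: conrotatory 4π opening of cyclobutenone 6 (4-OMe outward, dienyl inward) gives dienylketene 11, and its disrotatory 6π electrocyclisation followed by enolisation turns the four-membered ring into the six-membered ring C8–C1–C2–C3–C4–C5 (phenol 12), the two added ring atoms C4 and C5 being the former alkene carbons. PhI(OAc)2 then binds the phenol oxygen and departs as PhI to leave the 4-methoxyphenoxonium ion 13; the CH(CH3) carbon of alkene 10 adds to C5, the only ortho or para position of 13 without an oxygen donor, and the resulting p-methoxybenzylic cation is closed onto the enol ether carbon C1 (five-membered ring C1–C7–C6–C5–C8 by cation–enol ether collapse), after which acetate removes the methyl group from the O-methylated C2 carbonyl. Closest known reaction types: the thermal ring expansion of 4-alkenyl-4-alkoxycyclobutenones to phenols, and the cationic (5+2) cycloaddition of (E)-propenylarenes with phenoxonium ions released from p-quinone monoketals by acid or from 4-methoxyphenols by anodic or PhI(OAc)2 oxidation. C1 and C5 are fixed relative to each other because the two-carbon bridge can only span one face of the ring; C6 and C7 should come out trans because the (E) geometry of 10 is carried through the short-lived benzylic cation, and the aryl group is expected endo (under the three-carbon bridge) because the cation closes from the compact arrangement in which the anisyl ring lies stacked over the electron-rich ring, which leaves methyl exo. The step needs oxidation of 12 in preference to 10 (secured by the much lower oxidation potential of the tetraoxygenated phenol and its ligation to iodine through OH) and C-closure at C1 in preference to O-closure by the C8 carbonyl oxygen (expected to be kinetically favoured at low temperature in the weakly acidic, non-nucleophilic fluoro alcohol; both ortho positions are blocked, so no rearomatisation competes). The adduct forms as the racemate.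

**Step 6**
Reactants: 14 rac-(1S*,5R*,6R*,7S*)-enedione
Product: 15 (1S,5R,6R,7S)-1,3-dimethoxy-7-{4-methoxy-3-[tri(propan-2-yl)silyloxy]phenyl}-6-methyl-5-(prop-2-en-1-yl)bicyclo[3.2.1]oct-3-ene-2,8-dione
Conditions: preparative supercritical-fluid chromatography, amylose tris(3,5-dimethylphenylcarbamate) on silica, CO2/MeOH
Reagents that add atoms: none
Why: resolution by chromatography on a chiral stationary phase should separate the enantiomers of this rigid, UV-active enedione, and the absolute configuration of the collected enantiomer is to be assigned by X-ray analysis with anomalous dispersion.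

**Step 7**
Reactants: 15 (1S,5R,6R,7S)-enedione
Product: 17 (1S,5R,6R,7S,8S)-8-hydroxy-1,3-dimethoxy-7-{4-methoxy-3-[tri(propan-2-yl)silyloxy]phenyl}-6-methyl-5-(prop-2-en-1-yl)bicyclo[3.2.1]oct-3-en-2-one, via 8-epi alcohol 16 (not isolated)
Conditions: NaBH4 (0.5 equiv), MeOH/THF, −40 °C; aqueous work-up; crude 16, KOt-Bu (0.2 equiv), THF/t-BuOH, 0 °C to rt
Reagents that add atoms: none
Why: hydride should add to the strained one-carbon-bridge ketone C8 (the conjugated C2 carbonyl next to the quaternary C1 is left) from the open side above the flat C2–C3–C4 enone bridge, as in additions to 7-norbornenone-type ketones, giving the 8R alcohol 16 with OH beside the exo 6-methyl group; catalytic KOt-Bu then equilibrates this β-hydroxy ketone by reversible retro-aldol/aldol reaction across C1–C8 (the ring-opened aldehyde can re-close only on the face of C1 that its tether reaches, so C1 is kept) to the 8S epimer 17, expected to be thermodynamically preferred because OH then lies over the planar bridge and the 1,3-clash with the methyl group is gone.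

**Step 8**
Reactants: 17 (1S,5R,6R,7S,8S)-hydroxy enone
Product: 18 (1S,3S,5S,6R,7S,8S)-8-hydroxy-1,3-dimethoxy-7-{4-methoxy-3-[tri(propan-2-yl)silyloxy]phenyl}-6-methyl-5-(prop-2-en-1-yl)bicyclo[3.2.1]octan-2-one
Conditions: [(Ph3P)CuH]6 (0.5 equiv), H2O (5 equiv), degassed PhH/THF, rt
Reagents that add atoms: none
Why: copper hydride conjugate reduction transfers hydride to the β-carbon C4 of the α-methoxy enone without touching the isolated allyl alkene, and the copper enolate should be protonated at C3 from the exo side (the endo side is covered by the 7-aryl group and the syn C8–OH can relay the proton), which gives H exo and OMe endo, that is 3S, in a non-basic medium that avoids later epimerisation.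

**Step 9**
Reactants: 18 silyl-protected hydroxy ketone
Product: 19 (1S,3S,5S,6R,7S,8S)-8-hydroxy-7-(3-hydroxy-4-methoxyphenyl)-1,3-dimethoxy-6-methyl-5-(prop-2-en-1-yl)bicyclo[3.2.1]octan-2-one
Conditions: HF·pyridine, THF/pyridine, 0 °C to rt
Reagents that add atoms: none
Why: fluoride cleavage of the aryl silyl ether under weakly acidic conditions is chosen over basic fluoride so that the C3 centre next to the ketone and the β-hydroxy ketone unit (retro-aldol) are not disturbed.

**Compound list**

1 | dimethyl squarate (3,4-dimethoxycyclobut-3-ene-1,2-dione) | COC1=C(OC)C(=O)C1=O | starting material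
2 | pent-1-en-4-yne | C=CCC#C | starting material
3 | lithium pent-4-en-1-yn-1-ide | [Li]C#CCC=C | intermediate
4 | lithium 2,3-dimethoxy-4-oxo-1-(pent-4-en-1-yn-1-yl)cyclobut-2-en-1-olate (racemic) | [Li]OC1(C#CCC=C)C(OC)=C(OC)C1=O | intermediate
5 | 2,3,4-trimethoxy-4-(pent-4-en-1-yn-1-yl)cyclobut-2-en-1-one (racemic) | COC1=C(OC)C(OC)(C#CCC=C)C1=O | intermediate
6 | 2,3,4-trimethoxy-4-[(1Z)-penta-1,4-dien-1-yl]cyclobut-2-en-1-one (racemic) | COC1=C(OC)C(OC)(/C=C\CC=C)C1=O | intermediate
7 | 5-bromo-2-methoxyphenol | COc1ccc(Br)cc1O | starting material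
8 | 4,4,5,5-tetramethyl-2-[(1E)-prop-1-en-1-yl]-1,3,2-dioxaborolane | C/C=C/B1OC(C)(C)C(C)(C)O1 | starting material
9 | 2-methoxy-5-[(1E)-prop-1-en-1-yl]phenol | COc1ccc(/C=C/C)cc1O | intermediate
10 | {2-methoxy-5-[(1E)-prop-1-en-1-yl]phenoxy}tri(propan-2-yl)silane | COc1ccc(/C=C/C)cc1O[Si](C(C)C)(C(C)C)C(C)C | intermediate
11 | (3Z,5Z)-2,3,4-trimethoxynona-1,3,5,8-tetraen-1-one (dienylketene) | O=C=C(OC)/C(OC)=C(OC)\C=C/CC=C | intermediate
12 | 2,3,4-trimethoxy-6-(prop-2-en-1-yl)phenol | C=CCc1cc(OC)c(OC)c(OC)c1O | intermediate
13 | methyl[2,3-dimethoxy-4-oxo-5-(prop-2-en-1-yl)cyclohexa-2,5-dien-1-ylidene]oxidanium acetate (4-methoxyphenoxonium ion of 12) | CC(=O)[O-].O=C1C(CC=C)=CC(=[O+]C)C(OC)=C1OC | intermediate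
14 | rac-(1S*,5R*,6R*,7S*)-1,3-dimethoxy-7-{4-methoxy-3-[tri(propan-2-yl)silyloxy]phenyl}-6-methyl-5-(prop-2-en-1-yl)bicyclo[3.2.1]oct-3-ene-2,8-dione (both enantiomers) | C=CC[C@]12C=C(OC)C(=O)[C@](OC)([C@H](c3ccc(OC)c(O[Si](C(C)C)(C(C)C)C(C)C)c3)[C@H]1C)C2=O.C=CC[C@@]12C=C(OC)C(=O)[C@@](OC)([C@@H](c3ccc(OC)c(O[Si](C(C)C)(C(C)C)C(C)C)c3)[C@@H]1C)C2=O | intermediate
15 | (1S,5R,6R,7S)-1,3-dimethoxy-7-{4-methoxy-3-[tri(propan-2-yl)silyloxy]phenyl}-6-methyl-5-(prop-2-en-1-yl)bicyclo[3.2.1]oct-3-ene-2,8-dione | C=CC[C@]12C=C(OC)C(=O)[C@](OC)([C@H](c3ccc(OC)c(O[Si](C(C)C)(C(C)C)C(C)C)c3)[C@H]1C)C2=O | intermediate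
16 | (1S,5R,6R,7S,8R)-8-hydroxy-1,3-dimethoxy-7-{4-methoxy-3-[tri(propan-2-yl)silyloxy]phenyl}-6-methyl-5-(prop-2-en-1-yl)bicyclo[3.2.1]oct-3-en-2-one | C=CC[C@]12C=C(OC)C(=O)[C@](OC)([C@H](c3ccc(OC)c(O[Si](C(C)C)(C(C)C)C(C)C)c3)[C@H]1C)[C@@H]2O | intermediate
17 | (1S,5R,6R,7S,8S)-8-hydroxy-1,3-dimethoxy-7-{4-methoxy-3-[tri(propan-2-yl)silyloxy]phenyl}-6-methyl-5-(prop-2-en-1-yl)bicyclo[3.2.1]oct-3-en-2-one | C=CC[C@]12C=C(OC)C(=O)[C@](OC)([C@H](c3ccc(OC)c(O[Si](C(C)C)(C(C)C)C(C)C)c3)[C@H]1C)[C@H]2O | intermediate
18 | (1S,3S,5S,6R,7S,8S)-8-hydroxy-1,3-dimethoxy-7-{4-methoxy-3-[tri(propan-2-yl)silyloxy]phenyl}-6-methyl-5-(prop-2-en-1-yl)bicyclo[3.2.1]octan-2-one | C=CC[C@]12C[C@H](OC)C(=O)[C@](OC)([C@H](c3ccc(OC)c(O[Si](C(C)C)(C(C)C)C(C)C)c3)[C@H]1C)[C@H]2O | intermediate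
19 | (1S,3S,5S,6R,7S,8S)-8-hydroxy-7-(3-hydroxy-4-methoxyphenyl)-1,3-dimethoxy-6-methyl-5-(prop-2-en-1-yl)bicyclo[3.2.1]octan-2-one | C=CC[C@]12C[C@H](OC)C(=O)[C@](OC)([C@H](c3ccc(OC)c(O)c3)[C@H]1C)[C@H]2O | target

**Totals**

Total step count: 9. Longest linear sequence: 7 steps (1, 2, 5, 6, 7, 8, 9 from dimethyl squarate; the aryl branch 3, 4, 5–9 is equally long).

**Steps most likely to fail, with fallbacks**

Step 5. What may go wrong: capture of the benzylic cation by the C8 carbonyl oxygen instead of C1 (hydrobenzofuranone formation), oxidation of the alkene partner by the iodine reagent, or incompatibility of the two stages in one flask. The fallback sets out from 6 and comes back at 14. Cyclobutenone 6 is heated alone (PhMe, 110 °C) and phenol 12 is isolated. It is oxidised with PhI(OAc)2 in MeOH at 0 °C to the p-quinone monoketal 2,3,4,4-tetramethoxy-6-(prop-2-en-1-yl)cyclohexa-2,5-dien-1-one F1. F1 is then ionised with catalytic Me3SiOSO2CF3 in CH2Cl2 at −78 °C in the presence of 10. This releases the same phenoxonium ion without an oxidant and under strictly kinetic conditions, and should give 14.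

Step 7. What may go wrong: hydride delivery to C8 from the wrong face that cannot be corrected because the retro-aldol equilibration is slow, or diversion of the ring-opened keto-aldehyde before it re-closes. The fallback sets out from 15 and comes back at 17. Dione 15 is reduced with an NADPH-dependent ketoreductase chosen from a panel (glucose/glucose dehydrogenase recycling, aqueous buffer/DMSO, 30 °C). The face of C8 is then selected by the enzyme rather than by the substrate, and enzymes of either facial preference are available. This fallback makes no new compound (F0).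

Step 8. What may go wrong: slow hydride transfer to the hindered β-carbon C4 beside the quaternary C5, loss of hydride to the free C8–OH, or protonation of the enolate at C3 from the endo side. The fallback sets out from 15 and comes back at 18. The copper hydride reduction is carried out one stage earlier on enedione 15, which has a more electron-poor enone, no hydroxyl group and an exo face at C3 free of any C8 substituent. This should give (1S,3S,5S,6R,7S)-1,3-dimethoxy-7-{4-methoxy-3-[tri(propan-2-yl)silyloxy]phenyl}-6-methyl-5-(prop-2-en-1-yl)bicyclo[3.2.1]octane-2,8-dione F2. The C8 ketone of F2 is then reduced (NaBH4, MeOH, −78 °C, or the ketoreductase named above) and the C8 epimers are separated by chromatography to reach 18. Base equilibration is avoided here because C3 is by then epimerisable.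

**Further compounds**

F1 | step 5 | 2,3,4,4-tetramethoxy-6-(prop-2-en-1-yl)cyclohexa-2,5-dien-1-one | C=CCC1=CC(OC)(OC)C(OC)=C(OC)C1=O
F0 | step 7 | none | none
F2 | step 8 | (1S,3S,5S,6R,7S)-1,3-dimethoxy-7-{4-methoxy-3-[tri(propan-2-yl)silyloxy]phenyl}-6-methyl-5-(prop-2-en-1-yl)bicyclo[3.2.1]octane-2,8-dione | C=CC[C@]12C[C@H](OC)C(=O)[C@](OC)([C@H](c3ccc(OC)c(O[Si](C(C)C)(C(C)C)C(C)C)c3)[C@H]1C)C2=O
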